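**Plan**
- **Cuts:** (a) the two tert-butyl esters. (b) The aryl–C(=O) bond, traced back to its O-acyl isomer, the o-iodoaryl trienoate 18; its ester C–O bond then leads to iodophenol 10 and half-ester 17. (c) C3–C4 of the heptenoate chain. (d) The CH–vinyl bond at the stereocentre. (e) In 17, C2=C3, and the C6 dienal back to furan plus a diazoacetate.
- **Enabling feature:** the phenol O sits on the ring carbon next to the one that carries the ketone (O–C(ar)–C(ar)–C=O). The other ortho carbon holds the sec-alkyl chain and the para carbon holds OMe, so an acyl group parked on that O can move to only one ring carbon. Iodine at that carbon is the traceless trigger.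
- **Forward order:** the benzene ring is bought with 1. The sequence is vinyl, (R)-butenyl, heptenoate chain, iodine, O-acylation with the complete C8 trienedioate, 1,3 O→C acyl shift, double ester cleavage. No ring of the target is built; only a transient four-membered ring appears in the key step.
- **Stereochemistry:** the single (R)-centre comes from ligand control in a nickel-catalysed hydrovinylation and is not touched afterwards. The E-alkenes come from a stereoretentive Suzuki coupling, iodine equilibration and a Doebner condensation.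

Key step: step 11

Assumption: the stereocentre of the given SMILES is (R). The hydrovinylation ligand is taken in the enantiomeric series that delivers the (R)-3-arylbut-1-ene. (E)-3-Iodoacrylic acid and tert-butyl diazoacetate are treated as commercial.

Step 1
Reactants: 1 2-hydroxy-5-methoxybenzaldehyde
Product: 2 2-[(tert-butyldimethylsilyl)oxy]-5-methoxybenzaldehyde
Conditions: TBSCl, imidazole, DMF, rt
Reagents that add atoms: tert-butyldimethylsilyl chloride, CC(C)(C)[Si](C)(C)Cl
Why: Imidazole-promoted silyl ether formation masks the acidic OH against the ylide, the cationic nickel hydride and the borane, and the group later leaves with fluoride without harm to a tert-butyl ester.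

Step 2
Reactants: 2 2-[(tert-butyldimethylsilyl)oxy]-5-methoxybenzaldehyde
Product: 3 tert-butyl(2-ethenyl-4-methoxyphenoxy)dimethylsilane
Conditions: MePPh3Br, KOtBu (slightly less than the salt), THF, 0 °C to rt
Reagents that add atoms: methyltriphenylphosphonium bromide, C[P+](c1ccccc1)(c1ccccc1)c1ccccc1.[Br-]
Why: Wittig methylenation of an aromatic aldehyde with the non-stabilised ylide is fast at 0 °C and should leave the aryl silyl ether intact when no free base remains.

Step 3
Reactants: 3 tert-butyl(2-ethenyl-4-methoxyphenoxy)dimethylsilane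
Product: 4 (R)-[2-(but-3-en-2-yl)-4-methoxyphenoxy](tert-butyl)dimethylsilane
Conditions: ethylene (1 atm), [(allyl)NiBr]2 (cat.), BINOL-derived phosphoramidite bearing a bis(1-phenylethyl)amino group (cat.), NaB[3,5-(CF3)2C6H3]4, CH2Cl2, −70 °C
Reagents that add atoms: ethylene, C=C
Why: In this nickel-catalysed asymmetric hydrovinylation of a vinylarene the cationic Ni–H adds to the styrene to give an η3-benzyl complex, ethylene inserts at the benzylic carbon and β-hydride elimination releases the 3-arylbut-1-ene, the chiral ligand choosing the styrene face and so setting the (R)-centre, while the low temperature suppresses isomerisation to the conjugated 2-arylbut-2-ene.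

Step 4
Reactants: 5 (E)-3-iodoprop-2-enoic acid
Product: 6 tert-butyl (E)-3-iodoprop-2-enoate
Conditions: isobutene, H2SO4 (cat.), CH2Cl2, sealed vessel, rt
Reagents that add atoms: 2-methylpropene, CC(C)=C
Why: Acid-catalysed addition of the carboxylic acid to isobutene (tert-butyl ester formation) uses no base or nucleophile that could add to or isomerise the β-iodoacrylate.

Step 5
Reactants: 4 (R)-[2-(but-3-en-2-yl)-4-methoxyphenoxy](tert-butyl)dimethylsilane; 6 tert-butyl (E)-3-iodoprop-2-enoate
Product: 8 tert-butyl (2E,6R)-6-{2-[(tert-butyldimethylsilyl)oxy]-5-methoxyphenyl}hept-2-enoate, via B-alkyl-9-BBN adduct 7 (not isolated)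
Conditions: 9-BBN-H, THF, rt; then 6, PdCl2(dppf) (cat.), AsPh3 (cat.), Cs2CO3, DMF/THF/H2O, rt
Reagents that add atoms: 9-borabicyclo[3.3.1]nonane, B1C2CCCC1CCC2 (its atoms are kept in 7 only)
Why: Anti-Markovnikov hydroboration of the monosubstituted alkene followed by B-alkyl Suzuki–Miyaura coupling with a β-iodoacrylate should retain the E geometry and leave the benzylic centre alone, because oxidative addition to the vinyl iodide is fast at rt and dppf suppresses β-hydride elimination.

Step 6
Reactants: 8 tert-butyl (2E,6R)-6-{2-[(tert-butyldimethylsilyl)oxy]-5-methoxyphenyl}hept-2-enoate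
Product: 9 tert-butyl (2E,6R)-6-(2-hydroxy-5-methoxyphenyl)hept-2-enoate
Conditions: TBAF, AcOH (1:1), THF, 0 °C
Reagents that add atoms: none
Why: Fluoride-induced cleavage of an aryl silyl ether is selective for Si–O, and the acetic acid buffer protonates the phenoxide before it can act as a base or a Michael donor towards the enoate.

Step 7
Reactants: 9 tert-butyl (2E,6R)-6-(2-hydroxy-5-methoxyphenyl)hept-2-enoate
Product: 10 tert-butyl (2E,6R)-6-(2-hydroxy-3-iodo-5-methoxyphenyl)hept-2-enoate
Conditions: NIS, p-TsOH (cat.), MeCN, 0 °C to rt, dark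
Reagents that add atoms: N-iodosuccinimide, O=C1CCC(=O)N1I
Why: In this electrophilic aromatic iodination the OH is the strongest donor, its para carbon is blocked by OMe and one ortho carbon by the alkyl chain, so iodine should enter at the remaining ortho carbon, and the electron-poor enoate does not react with NIS.

Step 8
Reactants: 11 furan (excess, also the solvent); 12 tert-butyl diazoacetate
Product: 15 tert-butyl (2E,4E)-6-oxohexa-2,4-dienoate, via oxabicyclohexene cyclopropane 13 (not isolated), via (2E,4Z)-dienal 14 (not isolated)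
Conditions: Rh2(OAc)4 (cat.), slow addition of 12 to furan, rt; evaporate; I2 (cat.), CH2Cl2, rt
Reagents that add atoms: none
Why: Rhodium-carbenoid cyclopropanation of furan gives a donor–acceptor cyclopropane that opens spontaneously to the dienal (furan unravelling), and iodine-catalysed Z to E isomerisation then leads to the thermodynamic (2E,4E) isomer.

Step 9
Reactants: 15 tert-butyl (2E,4E)-6-oxohexa-2,4-dienoate
Product: 17 (2E,4E,6E)-8-tert-butoxy-8-oxoocta-2,4,6-trienoic acid, via dienylidenemalonic acid 16 (not isolated)
Conditions: malonic acid, pyridine, piperidine (cat.), 60–80 °C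
Reagents that add atoms: malonic acid, OC(=O)CC(=O)O
Why: The Doebner modification of the Knoevenagel condensation gives the E-enoic acid directly by condensation and decarboxylation, so the two ends of the C8 diacid are differentiated without a protecting-group step, and the tert-butyl ester is inert to warm pyridine.

Step 10
Reactants: 10 tert-butyl (2E,6R)-6-(2-hydroxy-3-iodo-5-methoxyphenyl)hept-2-enoate; 17 (2E,4E,6E)-8-tert-butoxy-8-oxoocta-2,4,6-trienoic acid
Product: 18 1-tert-butyl 8-{2-[(2R,5E)-7-tert-butoxy-7-oxohept-5-en-2-yl]-6-iodo-4-methoxyphenyl} (2E,4E,6E)-octa-2,4,6-trienedioate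
Conditions: DCC, DMAP (0.2 equiv), CH2Cl2, 0 °C to rt
Reagents that add atoms: none
Why: In the Steglich esterification the acylpyridinium ion formed from the O-acylisourea is reactive enough for the 2,6-disubstituted but fairly acidic iodophenol, and the neutral conditions keep the all-E triene and both tert-butyl esters intact.

Step 11
Reactants: 18 1-tert-butyl 8-{2-[(2R,5E)-7-tert-butoxy-7-oxohept-5-en-2-yl]-6-iodo-4-methoxyphenyl} (2E,4E,6E)-octa-2,4,6-trienedioate
Product: 22 tert-butyl (2E,4E,6E)-8-{3-[(2R,5E)-7-tert-butoxy-7-oxohept-5-en-2-yl]-2-hydroxy-5-methoxyphenyl}-8-oxoocta-2,4,6-trienoate, via aryllithium 19 (not isolated), via benzoxete lithium alkoxide 20 (not isolated), via chelated lithium phenolate 21 (not isolated)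
Conditions: n-BuLi (1.05 equiv, precooled, run down the cold flask wall), THF/Et2O/pentane 4:1:1, 0.01 M, −100 °C, 5 min; then AcOH in THF at −100 °C
Reagents that add atoms: n-butyllithium, [Li]CCCC (lithium is kept in 19–21 only)
Why: Iodine–lithium exchange at the ring carbon next to the acyloxy group should outrun addition of n-BuLi to the three ester carbonyls and to the polyene (the order of rates that underlies exchange-initiated cyclisations of iodo esters and iodo enoates) and gives aryllithium 19, whose lithium is held by the neighbouring ester C=O. 19 attacks that carbonyl carbon in a 4-exo-trig closure to the benzoxete alkoxide 20, which opens at once at its ring C–O bond to the chelated phenolate 21; this is the anionic Fries rearrangement (1,3 O→C acyl shift) known for o-haloaryl esters after halogen–metal exchange. The four-membered ring is transient, its hemiketal carbon is lost again, no stereocentre is created in 22, and the (R)-centre and the four E-alkenes are not involved. Site selectivity is fixed by the iodine, which sits on the only ortho carbon left open by the sec-alkyl group (other ortho) and OMe (para). 1,2- over 1,4-attack is secured by the Z (s-trans) ester conformation, which places the C=O carbon and not Cβ next to C–Li, whereas the 6-endo route to a dihydrocoumarin needs the disfavoured E rotamer. Over-addition is excluded because the ketone is born as a chelated, electron-rich phenolate, and high dilution with an acid quench at −100 °C should suppress intermolecular conjugate addition and oxa-Michael closure to a chromanone.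

Step 12
Reactants: 22 tert-butyl (2E,4E,6E)-8-{3-[(2R,5E)-7-tert-butoxy-7-oxohept-5-en-2-yl]-2-hydroxy-5-methoxyphenyl}-8-oxoocta-2,4,6-trienoate
Product: 23 (2E,4E,6E)-8-{3-[(2R,5E)-6-carboxyhex-5-en-2-yl]-2-hydroxy-5-methoxyphenyl}-8-oxoocta-2,4,6-trienoic acid (target)
Conditions: TFA/CH2Cl2 1:3, 0 °C to rt, dark; co-evaporation with toluene
Reagents that add atoms: none
Why: Acidolysis of tert-butyl esters (alkyl–oxygen cleavage, the cation leaving as isobutene) frees both acids in one operation without base, which could trigger oxa-Michael closure or retro-aldol cleavage of the trienone, and the hydrogen-bonded o-hydroxyaryl ketone and the benzylic centre should be stable to TFA at this temperature.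

**Compound list**
1 | 2-hydroxy-5-methoxybenzaldehyde | COc1ccc(O)c(C=O)c1 | starting material
2 | 2-[(tert-butyldimethylsilyl)oxy]-5-methoxybenzaldehyde | COc1ccc(O[Si](C)(C)C(C)(C)C)c(C=O)c1 | intermediate
3 | tert-butyl(2-ethenyl-4-methoxyphenoxy)dimethylsilane | COc1ccc(O[Si](C)(C)C(C)(C)C)c(C=C)c1 | intermediate
4 | (R)-[2-(but-3-en-2-yl)-4-methoxyphenoxy](tert-butyl)dimethylsilane | COc1ccc(O[Si](C)(C)C(C)(C)C)c([C@H](C)C=C)c1 | intermediate
5 | (E)-3-iodoprop-2-enoic acid | OC(=O)/C=C/I | starting material
6 | tert-butyl (E)-3-iodoprop-2-enoate | CC(C)(C)OC(=O)/C=C/I | intermediate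
7 | 9-{(3R)-3-[2-(tert-butyldimethylsilyloxy)-5-methoxyphenyl]butyl}-9-borabicyclo[3.3.1]nonane | COc1ccc(O[Si](C)(C)C(C)(C)C)c([C@H](C)CCB2C3CCCC2CCC3)c1 | intermediate
8 | tert-butyl (2E,6R)-6-{2-[(tert-butyldimethylsilyl)oxy]-5-methoxyphenyl}hept-2-enoate | COc1ccc(O[Si](C)(C)C(C)(C)C)c([C@H](C)CC/C=C/C(=O)OC(C)(C)C)c1 | intermediate
9 | tert-butyl (2E,6R)-6-(2-hydroxy-5-methoxyphenyl)hept-2-enoate | COc1ccc(O)c([C@H](C)CC/C=C/C(=O)OC(C)(C)C)c1 | intermediate
10 | tert-butyl (2E,6R)-6-(2-hydroxy-3-iodo-5-methoxyphenyl)hept-2-enoate | COc1cc(I)c(O)c([C@H](C)CC/C=C/C(=O)OC(C)(C)C)c1 | intermediate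
11 | furan | c1ccoc1 | starting material
12 | tert-butyl diazoacetate | CC(C)(C)OC(=O)C=[N+]=[N-] | starting material
13 | tert-butyl 2-oxabicyclo[3.1.0]hex-3-ene-6-carboxylate (racemic, exo isomer drawn) | CC(C)(C)OC(=O)[C@@H]1[C@H]2C=CO[C@@H]12 | intermediate
14 | tert-butyl (2E,4Z)-6-oxohexa-2,4-dienoate | CC(C)(C)OC(=O)/C=C/C=C\C=O | intermediate
15 | tert-butyl (2E,4E)-6-oxohexa-2,4-dienoate | CC(C)(C)OC(=O)/C=C/C=C/C=O | intermediate
16 | 2-[(2E,4E)-6-tert-butoxy-6-oxohexa-2,4-dien-1-ylidene]propanedioic acid | CC(C)(C)OC(=O)/C=C/C=C/C=C(C(=O)O)C(=O)O | intermediate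
17 | (2E,4E,6E)-8-tert-butoxy-8-oxoocta-2,4,6-trienoic acid | CC(C)(C)OC(=O)/C=C/C=C/C=C/C(=O)O | intermediate
18 | 1-tert-butyl 8-{2-[(2R,5E)-7-tert-butoxy-7-oxohept-5-en-2-yl]-6-iodo-4-methoxyphenyl} (2E,4E,6E)-octa-2,4,6-trienedioate | COc1cc(I)c(OC(=O)/C=C/C=C/C=C/C(=O)OC(C)(C)C)c([C@H](C)CC/C=C/C(=O)OC(C)(C)C)c1 | intermediate
19 | aryllithium from 18 (Li in place of I) | COc1cc([Li])c(OC(=O)/C=C/C=C/C=C/C(=O)OC(C)(C)C)c([C@H](C)CC/C=C/C(=O)OC(C)(C)C)c1 | intermediate
20 | lithium alkoxide of the 2H-benzoxet-2-ol (tetrahedral adduct; hemiketal carbon undefined and lost again) | COc1cc2c(OC2(O[Li])/C=C/C=C/C=C/C(=O)OC(C)(C)C)c([C@H](C)CC/C=C/C(=O)OC(C)(C)C)c1 | intermediate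
21 | lithium phenolate of 22 | COc1cc(C(=O)/C=C/C=C/C=C/C(=O)OC(C)(C)C)c(O[Li])c([C@H](C)CC/C=C/C(=O)OC(C)(C)C)c1 | intermediate
22 | tert-butyl (2E,4E,6E)-8-{3-[(2R,5E)-7-tert-butoxy-7-oxohept-5-en-2-yl]-2-hydroxy-5-methoxyphenyl}-8-oxoocta-2,4,6-trienoate | COc1cc(C(=O)/C=C/C=C/C=C/C(=O)OC(C)(C)C)c(O)c([C@H](C)CC/C=C/C(=O)OC(C)(C)C)c1 | intermediate
23 | (2E,4E,6E)-8-{3-[(2R,5E)-6-carboxyhex-5-en-2-yl]-2-hydroxy-5-methoxyphenyl}-8-oxoocta-2,4,6-trienoic acid | COc1cc(C(=O)/C=C/C=C/C=C/C(=O)O)c(O)c([C@H](C)CC/C=C/C(=O)O)c1 | target

**Step count**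
- Total step count: 12.
- Longest linear sequence: 9 steps (1, 2, 3, 5, 6, 7, 10, 11, 12).

**Steps most likely to fail**

**Step 11.**
- Risk: butyllithium may add to the trienoate or cleave the aryl ester before the exchange is complete, or the aryllithium may add to a second molecule instead of to its own ester.
- Fallback: the bond is made between separate partners at the aldehyde oxidation level and the ketone is reached by oxidation. It sets out from 10 and 15 and returns at 22.
- Aldehyde 15 is extended by a Wittig reaction with (triphenylphosphoranylidene)acetaldehyde in toluene to tert-butyl (2E,4E,6E)-8-oxoocta-2,4,6-trienoate F1.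
- Iodophenol 10 is deprotonated with MeMgCl/LiCl and exchanged with i-PrMgCl in THF at −30 °C to the doubly magnesiated phenolate F2.
- F2 adds 1,2 to F1 to give the benzylic trienyl carbinol F3 (both epimers).
- MnO2 in CH2Cl2 oxidises this doubly activated alcohol to 22.

**Step 3.**
- Risk: the bulky ortho silyloxy group may slow the insertion, lower the facial selectivity, or leave time for isomerisation of the product alkene into conjugation.
- Fallback: the C–C bond formation is split into C–B and then C–C. It sets out from 3 and returns at 4.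
- Copper(I)-hydride-catalysed Markovnikov asymmetric hydroboration of 3 with pinacolborane (CuCl, NaOtBu, DTBM-SEGPHOS, toluene, rt) gives the (S)-benzylic pinacol boronate F4.
- Zweifel olefination (vinylmagnesium bromide, then I2, then NaOMe, THF/MeOH, −78 °C to rt) replaces boron by vinyl with retention at the migrating carbon and gives 4.

**Step 9.**
- Risk: piperidine or malonate may add in a conjugate sense to the acceptor-substituted dienal, and the aldehyde may polymerise at the temperature needed for decarboxylation.
- Fallback: phosphorane olefination with an orthogonal ester. It sets out from 15 and returns at 17.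
- A Wittig reaction of 15 with allyl (triphenylphosphoranylidene)acetate in CH2Cl2 at rt gives 1-allyl 8-tert-butyl (2E,4E,6E)-octa-2,4,6-trienedioate F5.
- Pd(PPh3)4 and morpholine in THF remove the allyl group under neutral conditions and give 17.

**Further compounds**
F1 | step 11 | tert-butyl (2E,4E,6E)-8-oxoocta-2,4,6-trienoate | CC(C)(C)OC(=O)/C=C/C=C/C=C/C=O
F2 | step 11 | chloromagnesium 2-(chloromagnesio)phenolate derived from 10 | COc1cc([Mg]Cl)c(O[Mg]Cl)c([C@H](C)CC/C=C/C(=O)OC(C)(C)C)c1
F3 | step 11 | tert-butyl (2E,4E,6E)-8-{3-[(2R,5E)-7-tert-butoxy-7-oxohept-5-en-2-yl]-2-hydroxy-5-methoxyphenyl}-8-hydroxyocta-2,4,6-trienoate (both C-8 epimers) | COc1cc(C(O)/C=C/C=C/C=C/C(=O)OC(C)(C)C)c(O)c([C@H](C)CC/C=C/C(=O)OC(C)(C)C)c1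
F4 | step 3 | (S)-tert-butyl{4-methoxy-2-[1-(4,4,5,5-tetramethyl-1,3,2-dioxaborolan-2-yl)ethyl]phenoxy}dimethylsilane | COc1ccc(O[Si](C)(C)C(C)(C)C)c([C@H](C)B2OC(C)(C)C(C)(C)O2)c1
F5 | step 9 | 1-allyl 8-tert-butyl (2E,4E,6E)-octa-2,4,6-trienedioate | C=CCOC(=O)/C=C/C=C/C=C/C(=O)OC(C)(C)C
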